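**Strategy**

Daucane locants: C1 ring-fusion C–Me, C4 carbinol, C5 ring-fusion CH, C6 CH–OAr, C7=C8(Me), C9 CH–OAc, C10 CH2. The route rests on cutting the seven-membered ring at C7–C8 and C1–C10. This exploits that the ring holds a 2-oxygenated three-carbon unit (C8–C9–C10) opposite a four-carbon unit (C7–C6–C5–C1) anchored on the cyclopentane. The precursors are a vinylcyclopentene diene from (S)-terpinen-4-ol (its carbinol carbon becomes C4) and a siloxyvinyl diazoacetate. One Rh-catalysed cyclopropanation/divinylcyclopropane Cope operation forms both bonds, closes the ring and sets quaternary C1; the C8 ester later becomes the methyl of the C7=C8 alkene, and the C5=C6 alkene delivers H5 and O6.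

Key step: step 7

Remark: locants C1–C10 in the text are the daucane locants defined above; compound names use hydroazulene locants (C4 = 3, C5 = 3a, C6 = 4, C7 = 5, C8 = 6, C9 = 7, C10 = 8, C1 = 8a).
Assumption: commercial (S)-(+)-terpinen-4-ol is used as a single enantiomer (ee to be checked before use).

**Route**

Step 1
Reactants: 1 (S)-(+)-terpinen-4-ol
Product: 2 (S)-triethyl[(1-isopropyl-4-methylcyclohex-3-en-1-yl)oxy]silane
Conditions: TESOTf, 2,6-lutidine, CH2Cl2, −78 → 0 °C
Reagents that add atoms: triethylsilyl trifluoromethanesulfonate, CC[Si](CC)(CC)OS(=O)(=O)C(F)(F)F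
Why: Silyl triflate silylation of a hindered tertiary alcohol; the ether blocks β-elimination in step 3 and O–H insertion in step 7, and no stereocentre is touched.

Step 2
Reactants: 2 (S)-triethyl[(1-isopropyl-4-methylcyclohex-3-en-1-yl)oxy]silane
Product: 4 (S)-3-isopropyl-6-oxo-3-(triethylsilyloxy)heptanal, via ozonide 3 (not isolated)
Conditions: O3, CH2Cl2, −78 °C; then PPh3, −78 °C → rt
Reagents that add atoms: ozone, [O-][O+]=O
Why: Ozonolysis of the only alkene with reductive work-up gives the keto aldehyde; the silyl ether and the carbinol stereocentre are inert.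

Step 3
Reactants: 4 (S)-3-isopropyl-6-oxo-3-(triethylsilyloxy)heptanal
Product: 5 (R)-5-isopropyl-2-methyl-5-(triethylsilyloxy)cyclopent-1-ene-1-carbaldehyde
Conditions: piperidine, AcOH, benzene, 80 °C
Reagents that add atoms: none
Why: Amine-catalysed intramolecular aldol condensation (aldehyde enamine adds to the methyl ketone, five-ring closure, dehydration), the classical ring contraction of limonene-type keto aldehydes; the quaternary carbinol centre cannot epimerise.

Step 4
Reactants: 5 (R)-5-isopropyl-2-methyl-5-(triethylsilyloxy)cyclopent-1-ene-1-carbaldehyde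
Product: 6 (R)-triethyl[(1-isopropyl-3-methyl-2-vinylcyclopent-2-en-1-yl)oxy]silane
Conditions: Ph3PCH3Br, KOtBu, THF, 0 °C → rt
Reagents that add atoms: methyltriphenylphosphonium bromide, C[P+](c1ccccc1)(c1ccccc1)c1ccccc1.[Br-]
Why: Wittig methylenation of the enal gives the 1,3-diene C7=C6–C5=C1 without touching the silyl ether.

Step 5
Reactants: 7 methyl acetoacetate
Product: 8 methyl 2-diazo-3-oxobutanoate
Conditions: p-ABSA, Et3N, MeCN, 0 °C → rt
Reagents that add atoms: 4-acetamidobenzenesulfonyl azide, CC(=O)Nc1ccc(cc1)S(=O)(=O)N=[N+]=[N-]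
Why: Regitz diazo transfer to an active methylene compound.

Step 6
Reactants: 8 methyl 2-diazo-3-oxobutanoate
Product: 9 methyl 3-(tert-butyldimethylsilyloxy)-2-diazobut-3-enoate
Conditions: TBSOTf, Et3N, CH2Cl2, 0 °C
Reagents that add atoms: tert-butyldimethylsilyl trifluoromethanesulfonate, CC(C)(C)[Si](C)(C)OS(=O)(=O)C(F)(F)F
Why: Soft enolisation and O-silylation of the methyl ketone gives the 2-siloxyvinyl diazoacetate, the precursor of a donor/acceptor vinylcarbenoid.

Step 7
Reactants: 6 (R)-triethyl[(1-isopropyl-3-methyl-2-vinylcyclopent-2-en-1-yl)oxy]silane; 9 methyl 3-(tert-butyldimethylsilyloxy)-2-diazobut-3-enoate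
Product: 11 methyl (3R,8aR)-7-(tert-butyldimethylsilyloxy)-3-isopropyl-8a-methyl-3-(triethylsilyloxy)-1,2,3,5,8,8a-hexahydroazulene-6-carboxylate, via cis-divinylcyclopropane 10 (not isolated)
Conditions: Rh2(S-PTAD)4 (1 mol%), hexanes, −26 °C → rt, slow addition of 9 (1.5 equiv); then toluene, 100 °C
Reagents that add atoms: none
Why: The donor/acceptor rhodium carbenoid from 9 cyclopropanates the terminal vinyl group of 6 (carbenoid carbon C8 bonds to C7 and C6) with the siloxyvinyl group cis to the cyclopentenyl group, and cis-divinylcyclopropane 10 then undergoes a [3,3] Cope shift through the boat transition state, breaking C6–C8 and forming C1–C10. The closest known reaction type is the tandem cyclopropanation/Cope formal [4+3] cycloaddition of siloxyvinyldiazoacetates with dienes under chiral Rh(II) carboxylate catalysis. The seven-membered ring is closed by this stereospecific sigmatropic ring expansion of the cyclopropane. The one new stereocentre kept in 11, quaternary C1, is fixed by the cyclopropane configuration (carbenoid delivered by the catalyst to the Si face of the vinyl CH, C6) together with the ring-locked alkene geometry (methyl cis to C6), so that C10 enters anti to the C4 silyloxy group. The step needs site selectivity for the vinyl group over the tetrasubstituted ring alkene (sterics), the cis-divinyl arrangement (inherent to donor/acceptor carbenoids), catalyst control that overrides the C4 stereocentre, and heating to bring the Z-methyl-substituted alkene into the boat.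

Step 8
Reactants: 11 methyl (3R,8aR)-7-(tert-butyldimethylsilyloxy)-3-isopropyl-8a-methyl-3-(triethylsilyloxy)-1,2,3,5,8,8a-hexahydroazulene-6-carboxylate
Product: 13 methyl (3R,3aS,4S,8aR)-7-(tert-butyldimethylsilyloxy)-4-hydroxy-3-isopropyl-8a-methyl-3-(triethylsilyloxy)-1,2,3,3a,4,5,8,8a-octahydroazulene-6-carboxylate, via alkylborane 12 (not isolated)
Conditions: BH3·THF, THF, 0 °C → rt; then NaBO3·4H2O, H2O, rt
Reagents that add atoms: sodium perborate tetrahydrate, [Na+].[Na+].O[B-]1(O)OO[B-](O)(O)OO1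
Why: Hydroboration–oxidation adds H (to C5) and OH (to the less substituted C6) syn, on the face anti to both the angular C1 methyl and the allylic C4 silyloxy group (as in Δ5-steroids and cyclic allylic ethers), which should set the trans ring fusion and the C6 alcohol together; the push–pull siloxy acrylate is inert.

Step 9
Reactants: 13 methyl (3R,3aS,4S,8aR)-7-(tert-butyldimethylsilyloxy)-4-hydroxy-3-isopropyl-8a-methyl-3-(triethylsilyloxy)-1,2,3,3a,4,5,8,8a-octahydroazulene-6-carboxylate
Product: 15 (3R,3aS,4S,8aR)-4-hydroxy-3-isopropyl-8a-methyl-6-methylidene-3-(triethylsilyloxy)-2,3,3a,4,5,6,8,8a-octahydroazulen-7(1H)-one, via allylic alcohol 14 (not isolated)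
Conditions: DIBAL-H (4 equiv), CH2Cl2, −78 °C; then 1 M HCl, THF, 0 °C, short contact
Reagents that add atoms: none
Why: 1,2-Reduction of the β-siloxy acrylate followed by acid-induced loss of water and of the silyl group from the 3-siloxy allylic alcohol (Stork–Danheiser-type carbonyl transposition) turns the C8 ester carbon into the methylidene carbon of an α-methylene ketone at C9.

Step 10
Reactants: 15 (3R,3aS,4S,8aR)-4-hydroxy-3-isopropyl-8a-methyl-6-methylidene-3-(triethylsilyloxy)-2,3,3a,4,5,6,8,8a-octahydroazulen-7(1H)-one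
Product: 16 (3R,3aS,4S,8aR)-4-hydroxy-3-isopropyl-6,8a-dimethyl-3-(triethylsilyloxy)-2,3,3a,4,8,8a-hexahydroazulen-7(1H)-one
Conditions: RhCl3·3H2O (5 mol%), EtOH, 70 °C
Reagents that add atoms: none
Why: Rhodium hydride-mediated migration of the exocyclic enone alkene to the thermodynamically preferred endocyclic trisubstituted position creates the C7=C8 alkene and the C8 methyl group; 15 is used directly after step 9.

Step 11
Reactants: 17 4-hydroxybenzoic acid
Product: 19 4-(tert-butyldimethylsilyloxy)benzoic acid, via bis-silyl derivative 18 (not isolated)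
Conditions: TBSCl (2.5 equiv), imidazole, DMF, rt; then AcOH/THF/H2O, rt
Reagents that add atoms: tert-butyldimethylsilyl chloride, CC(C)(C)[Si](C)(C)Cl
Why: Exhaustive silylation followed by selective hydrolysis of the labile silyl ester leaves the acid-stable aryl silyl ether.

Step 12
Reactants: 16 (3R,3aS,4S,8aR)-4-hydroxy-3-isopropyl-6,8a-dimethyl-3-(triethylsilyloxy)-2,3,3a,4,8,8a-hexahydroazulen-7(1H)-one; 19 4-(tert-butyldimethylsilyloxy)benzoic acid
Product: 20 (3R,3aS,4S,8aR)-3-isopropyl-6,8a-dimethyl-7-oxo-3-(triethylsilyloxy)-1,2,3,3a,4,7,8,8a-octahydroazulen-4-yl 4-(tert-butyldimethylsilyloxy)benzoate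
Conditions: EDC·HCl, DMAP, CH2Cl2, rt
Reagents that add atoms: none
Why: Steglich esterification of the only free hydroxyl group (C6) proceeds with retention.

Step 13
Reactants: 20 (3R,3aS,4S,8aR)-3-isopropyl-6,8a-dimethyl-7-oxo-3-(triethylsilyloxy)-1,2,3,3a,4,7,8,8a-octahydroazulen-4-yl 4-(tert-butyldimethylsilyloxy)benzoate
Product: 21 (3R,3aS,4S,7R,8aR)-7-hydroxy-3-isopropyl-6,8a-dimethyl-3-(triethylsilyloxy)-1,2,3,3a,4,7,8,8a-octahydroazulen-4-yl 4-(tert-butyldimethylsilyloxy)benzoate
Conditions: NaBH4, CeCl3·7H2O, MeOH, −78 °C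
Reagents that add atoms: none
Why: Luche 1,2-reduction of the enone; hydride should add anti to the axial C1 methyl group (1,3 to the carbonyl), giving the C9 alcohol cis to that methyl, and the esters survive at low temperature.

Step 14
Reactants: 21 (3R,3aS,4S,7R,8aR)-7-hydroxy-3-isopropyl-6,8a-dimethyl-3-(triethylsilyloxy)-1,2,3,3a,4,7,8,8a-octahydroazulen-4-yl 4-(tert-butyldimethylsilyloxy)benzoate
Product: 22 (3R,3aS,4S,7S,8aR)-7-acetoxy-3-isopropyl-6,8a-dimethyl-3-(triethylsilyloxy)-1,2,3,3a,4,7,8,8a-octahydroazulen-4-yl 4-(tert-butyldimethylsilyloxy)benzoate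
Conditions: PPh3, DIAD, AcOH, THF, 0 °C → rt
Reagents that add atoms: acetic acid, CC(O)=O
Why: Mitsunobu esterification inverts C9 by SN2 attack of acetate from the less hindered face (the one the hydride used), installing the acetate cis to the C6 ester; SN2′ attack at C7 is disfavoured by the adjacent C6 aroyloxy group.

Step 15
Reactants: 22 (3R,3aS,4S,7S,8aR)-7-acetoxy-3-isopropyl-6,8a-dimethyl-3-(triethylsilyloxy)-1,2,3,3a,4,7,8,8a-octahydroazulen-4-yl 4-(tert-butyldimethylsilyloxy)benzoate
Product: 23 (3R,3aS,4S,7S,8aR)-7-acetoxy-3-hydroxy-3-isopropyl-6,8a-dimethyl-1,2,3,3a,4,7,8,8a-octahydroazulen-4-yl 4-hydroxybenzoate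
Conditions: TBAF, AcOH (1:1), THF, 0 °C → rt
Reagents that add atoms: none
Why: Buffered fluoride cleaves the aryl TBS ether and the tertiary TES ether without acyl migration or ester cleavage.

**Compound list**

1 | (S)-(+)-terpinen-4-ol | CC1=CC[C@](O)(C(C)C)CC1 | starting material
2 | (S)-triethyl[(1-isopropyl-4-methylcyclohex-3-en-1-yl)oxy]silane | CC1=CC[C@](O[Si](CC)(CC)CC)(C(C)C)CC1 | intermediate
3 | ozonide (1,2,4-trioxolane) of 2, mixture at the two ozonide carbons | CC12CC[C@@](O[Si](CC)(CC)CC)(C(C)C)CC(OO1)O2 | intermediate (not isolated)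
4 | (S)-3-isopropyl-6-oxo-3-(triethylsilyloxy)heptanal | O=CC[C@](O[Si](CC)(CC)CC)(C(C)C)CCC(C)=O | intermediate
5 | (R)-5-isopropyl-2-methyl-5-(triethylsilyloxy)cyclopent-1-ene-1-carbaldehyde | O=CC1=C(C)CC[C@@]1(O[Si](CC)(CC)CC)C(C)C | intermediate
6 | (R)-triethyl[(1-isopropyl-3-methyl-2-vinylcyclopent-2-en-1-yl)oxy]silane | C=CC1=C(C)CC[C@@]1(O[Si](CC)(CC)CC)C(C)C | intermediate
7 | methyl acetoacetate | COC(=O)CC(C)=O | starting material
8 | methyl 2-diazo-3-oxobutanoate | COC(=O)C(=[N+]=[N-])C(C)=O | intermediate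
9 | methyl 3-(tert-butyldimethylsilyloxy)-2-diazobut-3-enoate | COC(=O)C(=[N+]=[N-])C(=C)O[Si](C)(C)C(C)(C)C | intermediate
10 | methyl (1R,2S)-1-[1-(tert-butyldimethylsilyloxy)vinyl]-2-[(R)-5-isopropyl-2-methyl-5-(triethylsilyloxy)cyclopent-1-en-1-yl]cyclopropane-1-carboxylate | COC(=O)[C@]1(C(=C)O[Si](C)(C)C(C)(C)C)C[C@H]1C2=C(C)CC[C@@]2(O[Si](CC)(CC)CC)C(C)C | intermediate (not isolated)
11 | methyl (3R,8aR)-7-(tert-butyldimethylsilyloxy)-3-isopropyl-8a-methyl-3-(triethylsilyloxy)-1,2,3,5,8,8a-hexahydroazulene-6-carboxylate | COC(=O)C1=C(O[Si](C)(C)C(C)(C)C)C[C@@]2(C)CC[C@@](O[Si](CC)(CC)CC)(C(C)C)C2=CC1 | intermediate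
12 | alkylborane: 13 with BH2 in place of the 4-hydroxyl group, same configuration | COC(=O)C1=C(O[Si](C)(C)C(C)(C)C)C[C@@]2(C)CC[C@@](O[Si](CC)(CC)CC)(C(C)C)[C@@H]2[C@@H](B)C1 | intermediate (not isolated)
13 | methyl (3R,3aS,4S,8aR)-7-(tert-butyldimethylsilyloxy)-4-hydroxy-3-isopropyl-8a-methyl-3-(triethylsilyloxy)-1,2,3,3a,4,5,8,8a-octahydroazulene-6-carboxylate | COC(=O)C1=C(O[Si](C)(C)C(C)(C)C)C[C@@]2(C)CC[C@@](O[Si](CC)(CC)CC)(C(C)C)[C@@H]2[C@@H](O)C1 | intermediate
14 | (3R,3aS,4S,8aR)-7-(tert-butyldimethylsilyloxy)-6-(hydroxymethyl)-3-isopropyl-8a-methyl-3-(triethylsilyloxy)-1,2,3,3a,4,5,8,8a-octahydroazulen-4-ol | OCC1=C(O[Si](C)(C)C(C)(C)C)C[C@@]2(C)CC[C@@](O[Si](CC)(CC)CC)(C(C)C)[C@@H]2[C@@H](O)C1 | intermediate (not isolated)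
15 | (3R,3aS,4S,8aR)-4-hydroxy-3-isopropyl-8a-methyl-6-methylidene-3-(triethylsilyloxy)-2,3,3a,4,5,6,8,8a-octahydroazulen-7(1H)-one | O=C1C[C@@]2(C)CC[C@@](O[Si](CC)(CC)CC)(C(C)C)[C@@H]2[C@@H](O)CC1=C | intermediate
16 | (3R,3aS,4S,8aR)-4-hydroxy-3-isopropyl-6,8a-dimethyl-3-(triethylsilyloxy)-2,3,3a,4,8,8a-hexahydroazulen-7(1H)-one | O=C1C[C@@]2(C)CC[C@@](O[Si](CC)(CC)CC)(C(C)C)[C@@H]2[C@@H](O)C=C1C | intermediate
17 | 4-hydroxybenzoic acid | OC(=O)c1ccc(O)cc1 | starting material
18 | tert-butyldimethylsilyl 4-(tert-butyldimethylsilyloxy)benzoate | CC(C)(C)[Si](C)(C)OC(=O)c1ccc(O[Si](C)(C)C(C)(C)C)cc1 | intermediate (not isolated)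
19 | 4-(tert-butyldimethylsilyloxy)benzoic acid | OC(=O)c1ccc(O[Si](C)(C)C(C)(C)C)cc1 | intermediate
20 | (3R,3aS,4S,8aR)-3-isopropyl-6,8a-dimethyl-7-oxo-3-(triethylsilyloxy)-1,2,3,3a,4,7,8,8a-octahydroazulen-4-yl 4-(tert-butyldimethylsilyloxy)benzoate | O=C1C[C@@]2(C)CC[C@@](O[Si](CC)(CC)CC)(C(C)C)[C@@H]2[C@@H](OC(=O)c2ccc(O[Si](C)(C)C(C)(C)C)cc2)C=C1C | intermediate
21 | (3R,3aS,4S,7R,8aR)-7-hydroxy-3-isopropyl-6,8a-dimethyl-3-(triethylsilyloxy)-1,2,3,3a,4,7,8,8a-octahydroazulen-4-yl 4-(tert-butyldimethylsilyloxy)benzoate | O[C@@H]1C[C@@]2(C)CC[C@@](O[Si](CC)(CC)CC)(C(C)C)[C@@H]2[C@@H](OC(=O)c2ccc(O[Si](C)(C)C(C)(C)C)cc2)C=C1C | intermediate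
22 | (3R,3aS,4S,7S,8aR)-7-acetoxy-3-isopropyl-6,8a-dimethyl-3-(triethylsilyloxy)-1,2,3,3a,4,7,8,8a-octahydroazulen-4-yl 4-(tert-butyldimethylsilyloxy)benzoate | CC(=O)O[C@H]1C[C@@]2(C)CC[C@@](O[Si](CC)(CC)CC)(C(C)C)[C@@H]2[C@@H](OC(=O)c2ccc(O[Si](C)(C)C(C)(C)C)cc2)C=C1C | intermediate
23 | (3R,3aS,4S,7S,8aR)-7-acetoxy-3-hydroxy-3-isopropyl-6,8a-dimethyl-1,2,3,3a,4,7,8,8a-octahydroazulen-4-yl 4-hydroxybenzoate | CC(=O)O[C@H]1C[C@@]2(C)CC[C@@](O)(C(C)C)[C@@H]2[C@@H](OC(=O)c2ccc(O)cc2)C=C1C | target

**Step count and risks**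

Total step count: 15. Longest linear sequence: 12 (steps 1–4, 7–10, 12–15).

Steps most likely to fail:

Step 8. The risk is facial selectivity: borane may add syn to the angular methyl and the C4 silyloxy group, or without preference, because the C4 isopropyl group and the folded cycloheptadiene shield the required face; this would give the cis-fused C5/C6 epimer. The fallback sets out from 11 and comes back at 13. It turns the same facial preference into an addition that ends anti. mCPBA/NaHCO3 (CH2Cl2, 0 °C) epoxidises C5=C6 on the face the borane preferred, giving the epoxide F2. BF3·OEt2 (CH2Cl2, −78 °C) then triggers a Meinwald rearrangement: the C5–O bond ionises and the C6 hydrogen shifts to C5 anti to the departing oxygen, which places H5 trans to the angular methyl and gives the trans-fused C6 ketone F3. Reagent-controlled CBS reduction ((R)-Me-CBS, catecholborane, toluene, −78 °C) then returns 13.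

Step 7. The risks are mismatched double stereodifferentiation (catalyst against the C4 stereocentre) that erodes control of C1, and a Cope step of the congested divinylcyclopropane that lags behind decomposition of the donor/acceptor cyclopropane. The S catalyst is assigned by analogy with the sense of induction of this catalyst family on monosubstituted alkenes; if induction on 6 proves opposite, Rh2(R-PTAD)4 is used. The fallback sets out from 6 and comes back at 11; it separates the two bond formations so that each can be optimised alone. Rh2(esp)2-catalysed cyclopropanation of the vinyl group of 6 with the acceptor/acceptor carbenoid from diazo ketoester 8 gives the acetylcyclopropane F1, whose diastereomers are separated at this stage. Soft enolisation (TBSOTf, Et3N, CH2Cl2) converts F1 into the siloxyvinyl compound 10, which is heated in toluene to undergo the Cope rearrangement to 11.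

Step 10. The risks are over-isomerisation of the product γ-hydroxy enone to the 1,4-diketone by the rhodium hydride, loss of the TES ether in hot ethanol, and dimerisation of the α-methylene ketone before it isomerises. The fallback sets out from 15 and comes back at 16; it replaces hydride migration by saturation and regioselective dehydrogenation. Hydrogenation (H2, Pd/C, EtOAc) of the exocyclic alkene gives the saturated methyl ketone F4 as a C8 epimer mixture. TMSOTf/Et3N gives the more substituted trimethylsilyl enol ether with the C6 hydroxyl also silylated, the bis-silyl compound F5. Saegusa–Ito oxidation (Pd(OAc)2, MeCN), where β-hydride loss within the ring is possible only toward C7, followed by mild acidic work-up, gives 16.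

Further compounds
F1 | step 7 | methyl (1R,2S)-1-acetyl-2-[(R)-5-isopropyl-2-methyl-5-(triethylsilyloxy)cyclopent-1-en-1-yl]cyclopropane-1-carboxylate | COC(=O)[C@]1(C(C)=O)C[C@H]1C2=C(C)CC[C@@]2(O[Si](CC)(CC)CC)C(C)C
F2 | step 8 | 3a,4-epoxide of 11 on the face of the 8a-methyl group | COC(=O)C1=C(O[Si](C)(C)C(C)(C)C)C[C@@]2(C)CC[C@@](O[Si](CC)(CC)CC)(C(C)C)[C@]23O[C@@H]3C1
F3 | step 8 | 4-oxo analogue of 13 with trans ring fusion (H3a anti to the 8a-methyl group) | COC(=O)C1=C(O[Si](C)(C)C(C)(C)C)C[C@@]2(C)CC[C@@](O[Si](CC)(CC)CC)(C(C)C)[C@@H]2C(=O)C1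
F4 | step 10 | (3R,3aS,4S,8aR)-4-hydroxy-3-isopropyl-6,8a-dimethyl-3-(triethylsilyloxy)octahydroazulen-7(1H)-one, mixture at C6 | O=C1C[C@@]2(C)CC[C@@](O[Si](CC)(CC)CC)(C(C)C)[C@@H]2[C@@H](O)CC1C
F5 | step 10 | 7-trimethylsilyl enol ether (6,7-alkene) and 4-O-trimethylsilyl ether of F4 | C[Si](C)(C)OC=1C[C@@]2(C)CC[C@@](O[Si](CC)(CC)CC)(C(C)C)[C@@H]2[C@@H](O[Si](C)(C)C)CC=1C
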